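## The problem

Target 19 is 5,8-dihydroxy-7-methoxy-6-(3-methylbut-2-enyl)-3-(2,4,5-trimethoxyphenyl)chromen-4-one, an isoflavone. Every carbon of its benzo ring A (C4a, C5 to C8, C8a) is substituted, C2 of the pyranone ring C carries hydrogen, and C3 carries the trimethoxyphenyl ring B. There is no stereogenic centre and the prenyl double bond ends in two methyl groups, so the difficulty is purely regiochemical. Ring A needs OH at C5, prenyl at C6, OMe at C7 and OH at C8 in that order, with only one of its three exocyclic oxygens methylated, and ring C must close with the aryl group on C3 and not on C2. Three features limit late reagents. The 5,8-dihydroxy pair is a para-hydroquinone that air or metal oxidants convert into a quinone. The prenyl olefin does not survive hydrogenolysis, peracid or strong acid, which also cyclises it onto the C5 hydroxyl. The pyranone opens at C2 under strong base. The two phenols therefore travel as ethers that come off without hydrogen or a strong Lewis acid, and any peracid step has to precede the prenyl group. The plan rests on one mapping: C4 (a carbonyl on C4a) and O1 (on the neighbouring C8a) are the formyl carbon and ortho hydroxyl of a salicylaldehyde, and C2/C3 together stand at the oxidation level of an alkyne. Ring C can thus be closed by placing an alkyne between the aldehyde C–H bond and the phenol O–H bond, forming C3–C4 and O1–C2 in one operation.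

## Retrosynthesis

**Unmasking (19 from 17 from 16).** The last bonds cut are the two O–CH2OMe bonds at O5 and O8 and, one step earlier, the C2–Si bond. Methoxymethyl ethers are preferred to benzyl ethers, whose hydrogenolysis would saturate the prenyl group, and to methyl ethers, which could not be cleaved beside the four methoxy groups that must stay. They also serve as directing groups earlier in the route. The precursors are the bis(MOM) isoflavone 17 and its 2-trimethylsilyl derivative 16. The forward steps must cleave C–Si without opening the pyranone and exchange the acetals under acid mild enough for the prenyl group; the C5 ether, peri to the carbonyl, should fall first (monoether 18).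

**Ring C (16 from 12 and 15).** C3–C4 and O1–C2 are cut together. The neighbouring cut at C4–C4a would need a strongly acidic acylation beside the prenyl group. A cut at O1–C8a would need an aryne or a substitution on an unactivated, electron-rich ring. A cut at C3–C1' (cross-coupling) would leave ring C still to be built in several steps from the same aldehyde. The chosen cut divides 16 into salicylaldehyde 12, which holds every ring A substituent, and aryl(silyl)alkyne 15, which holds ring B. The forward reaction must activate the formyl C–H bond, insert the alkyne with the aryl-bearing carbon bonded to the acyl carbon, and close onto the only free hydroxyl next to the aldehyde.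

**Alkyne (15 from 13 and 14).** The aryl–alkynyl bond is cut, leading to 1-bromo-2,4,5-trimethoxybenzene 13 and ethynyltrimethylsilane 14. Homologation of the corresponding benzaldehyde followed by C-silylation would take two steps to the same compound. The coupling must achieve oxidative addition into an electron-rich aryl bromide, which calls for a bulky electron-rich phosphine.

**Formyl group (12 from 10 from 9).** The C4–C4a bond, formyl carbon to ring, is cut. Lithiation and DMF quench would require a third, separately removable protecting group on the phenol. Magnesium-mediated formylation instead uses the free hydroxyl as the director, and that hydroxyl is the one the key step needs. Phenol 10 has a single ring hydrogen, ortho to the hydroxyl, so the site is not in question. Phenol 10 comes from silyl ether 9 by O–Si cleavage. The forward step must C-formylate a carbon flanked by OH and OMOM, passing through salicyl alcohol 11, without harming the acetals or the olefin.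

**Prenyl group (9 from 6 and 7).** The bond from C6 of the future chromone to the prenyl CH2 is cut. O-prenylation and Claisen rearrangement would need a free ortho hydroxyl and would deliver the reversed allyl unit first; Friedel–Crafts prenylation is unselective. Directed metalation fits the substrate: the carbon to be alkylated lies between a MOM ether and a methoxy group. Precursor 6 is a tetraoxygenated benzene with two ring hydrogens; the partner is prenyl bromide 7. The base must choose the hydrogen flanked by OMOM and OMe over the one flanked by OMOM and the bulky silyl ether, and aryllithium 8 must attack the primary carbon of the bromide.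

**Oxygen pattern (6 from 5 from 3 from 2 from 1).** Cut in turn are the second O–MOM bond, the aryl C–O bond that replaced the formyl group (Dakin oxidation through formate 4), the O–Si bond and the first O–MOM bond. 5-Hydroxyvanillin 1 already has three adjacent oxygens with the right one methylated, and its formyl group is a latent fourth oxygen at the correct carbon. The hydroxyl para to the formyl group is the more acidic one, which allows the two phenols to be told apart: MOM on O4 (future O8) gives 2, then silyl on O3 (future O1) gives 3. The forward steps require clean monoalkylation and a peracid oxidation placed before any olefin is present.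

## Roads not taken

**Alternative 1:** Ring A would be built last by a photochemical Danheiser-type benzannulation. The cut removes C8–C8a, C7–C8, C5–C6 and C4a–C5 and leads to the diazoketone 2-(2-diazoacetyl)-5-(2,4,5-trimethoxyphenyl)pyran-4-one A2 and the ynol ether 1-methoxy-5-methylhex-4-en-1-yne A3. Irradiation would bring about Wolff rearrangement to a vinylketene, [2+2] cycloaddition with A3, four-electron opening of the cyclobutenone and six-electron closure onto the pyranone. The product would be 5-hydroxy-7-methoxy-6-(3-methylbut-2-enyl)-3-(2,4,5-trimethoxyphenyl)chromen-4-one A1.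

- Merits: four skeletal bonds and a ring form in one step, the C5 hydroxyl appears free, and the order OH/prenyl/OMe follows from the polarity of A3. Ring C and its aryl group exist beforehand, so C3 versus C2 is not in doubt; in this respect the road is better than the chosen one.
- Weak points: A1 has hydrogen at C8. The fourth oxygen would need a late para-hydroxylation (Elbs-type persulfate oxidation) of a phenol that also carries a prenyl olefin and an electron-rich ring B, a transformation that is rarely clean. A3 has a CH2 that is both propargylic and allylic and isomerises readily. A2 needs its own multistep pyranone synthesis. Irradiating a pyranone beside a trisubstituted olefin invites [2+2] side reactions.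
- Comparison: the chosen plan forms fewer bonds in its key step and carries a regiochemical question this road does not. Against that, it brings all ring A heteroatoms from a cheap aromatic compound and needs no oxidation after the prenyl group is in place.

**Alternative 2:** Ring C would be closed at C4–C4a by Friedel–Crafts acylation of (Z)-3-[2,5-bis(benzyloxy)-3-methoxy-4-(3-methylbut-2-enyl)phenoxy]-2-(2,4,5-trimethoxyphenyl)prop-2-enoic acid A5. Activation as the mixed trifluoroacetic anhydride or as the acid chloride with SnCl4 would give 5,8-bis(benzyloxy)-7-methoxy-6-(3-methylbut-2-enyl)-3-(2,4,5-trimethoxyphenyl)chromen-4-one A4.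

- Merits: C4a is the only unsubstituted ring carbon, the aryl group is fixed on C3 by construction, and no precious metal is needed. The regiochemistry is more certain than in the chosen plan, and the convergence is comparable.
- Weak points: a strong electrophile and a Lewis acid meet the prenyl olefin (protonation, cation–olefin cyclisation, chloride addition) and benzyl ethers ortho to the reacting site. The enol ether acid must keep the Z geometry and is prone to hydrolysis. The benzyl ethers cannot be removed by hydrogenolysis without saturating the prenyl group, and boron trihalide cleavage would expose the olefin to acid cyclisation onto O5.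
- Comparison: the chosen plan sets near-neutral ring-closing conditions and acetal protecting groups, whose removal the prenyl group tolerates, against the better regiochemical certainty of this road.

**Alternative 3:** Ring C would be made by aryne insertion, cutting O1–C8a and C4–C4a. CsF would release the aryne from [5-methoxy-3-(methoxymethoxy)-4-(3-methylbut-2-enyl)-2-(trimethylsilyl)phenyl] trifluoromethanesulfonate A7. The enolate oxygen of methyl 3-hydroxy-2-(2,4,5-trimethoxyphenyl)prop-2-enoate A8 would add at C8a, and the aryl anion at C4a would attack the ester with loss of methoxide. The product would be 7-methoxy-5-(methoxymethoxy)-6-(3-methylbut-2-enyl)-3-(2,4,5-trimethoxyphenyl)chromen-4-one A6.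

- Merits: fluoride at moderate temperature is gentler than an oxidative rhodium step, the aryl position is fixed beforehand, and the alkoxy group next to the aryne directs the nucleophile to the correct carbon.
- Weak points: A6, like A1, lacks the C8 oxygen, so the same late hydroxylation problem returns. A7 is a pentasubstituted arene that is no easier to prepare than aldehyde 12. The ambident enolate of A8 tends to arylate at carbon, which leads to acyl–alkylation instead of the chromone. The aryne can also undergo ene reactions with prenyl groups.
- Comparison: this road is milder and regiochemically safer in the ring closure. The chosen plan sets against it a complete oxygen pattern before the key step and only two deprotections after it.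

Key step: step 9

Remark on the chemistry: 19 has no stereogenic centre or stereogenic double bond, so no configuration is assigned anywhere in the route. Ring positions are numbered as in chromen-4-one.

## Route

Step 1
Reactants: 1 5-hydroxyvanillin (3,4-dihydroxy-5-methoxybenzaldehyde)
Product: 2 3-hydroxy-5-methoxy-4-(methoxymethoxy)benzaldehyde
Conditions: MOMCl (1.05 equiv), K2CO3 (1.0 equiv), acetone, 0 °C to rt
Reagents that add atoms: chloromethyl methyl ether, COCCl
Why: Williamson-type O-alkylation under acidity control: the hydroxyl para to the formyl group is the more acidic phenol, so one equivalent of carbonate should form its phenoxide selectively, as in the well-known selective 4-O-alkylation of 3,4-dihydroxybenzaldehydes.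

Step 2
Reactants: 2 3-hydroxy-5-methoxy-4-(methoxymethoxy)benzaldehyde
Product: 3 3-methoxy-4-(methoxymethoxy)-5-[tri(propan-2-yl)silyloxy]benzaldehyde
Conditions: TIPSCl (1.2 equiv), imidazole (2.5 equiv), DMF, rt
Reagents that add atoms: chlorotri(propan-2-yl)silane, CC(C)[Si](Cl)(C(C)C)C(C)C
Why: Standard silylation of the remaining phenol; the triisopropylsilyl ether is chosen because it withstands the methanolysis of step 3 and butyllithium in step 5 and, being bulky and non-coordinating, will not direct lithiation.

Step 3
Reactants: 3 3-methoxy-4-(methoxymethoxy)-5-[tri(propan-2-yl)silyloxy]benzaldehyde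
Product: 5 3-methoxy-4-(methoxymethoxy)-5-[tri(propan-2-yl)silyloxy]phenol, via aryl formate 4 (not isolated)
Conditions: mCPBA (1.3 equiv), CH2Cl2, 0 °C to rt; aq. NaHCO3 wash; then Et3N (0.2 equiv), MeOH, rt
Reagents that add atoms: 3-chloroperoxybenzoic acid, OOC(=O)c1cccc(Cl)c1
Why: Dakin oxidation in its Baeyer–Villiger form: the electron-rich aryl group, with an alkoxy group para to the carbonyl, migrates in the Criegee intermediate to give formate 4, which mild methanolysis cleaves to the phenol. The peracid is used before any olefin is present.

Step 4
Reactants: 5 3-methoxy-4-(methoxymethoxy)-5-[tri(propan-2-yl)silyloxy]phenol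
Product: 6 [3-methoxy-2,5-bis(methoxymethoxy)phenoxy]tri(propan-2-yl)silane
Conditions: MOMCl (1.5 equiv), i-Pr2NEt (2.0 equiv), CH2Cl2, 0 °C to rt
Reagents that add atoms: chloromethyl methyl ether, COCCl
Why: Routine methoxymethylation of a phenol under amine base, which leaves the silyl ether untouched; the new acetal masks the future O5 and is the second directing group for step 5.

Step 5
Reactants: 6 [3-methoxy-2,5-bis(methoxymethoxy)phenoxy]tri(propan-2-yl)silane, 7 prenyl bromide (1-bromo-3-methylbut-2-ene)
Product: 9 [3-methoxy-2,5-bis(methoxymethoxy)-4-(3-methylbut-2-enyl)phenoxy]tri(propan-2-yl)silane, via aryllithium 8 (not isolated)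
Conditions: n-BuLi (1.2 equiv), THF, 0 °C; then CuBr·SMe2 (10 mol %), 7 (1.5 equiv), −78 °C to rt
Reagents that add atoms: none
Why: Directed ortho-metalation followed by copper-catalysed allylic alkylation: the hydrogen between the MOM ether and the methoxy group has two cooperating directors, whereas the other ring hydrogen is shielded by the bulky silyl ether. The arylcopper species should attack the unhindered primary carbon of the bromide, giving the linear prenyl group; the lithium is para to the silyl ether, so no silyl migration is expected.

Step 6
Reactants: 9 [3-methoxy-2,5-bis(methoxymethoxy)-4-(3-methylbut-2-enyl)phenoxy]tri(propan-2-yl)silane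
Product: 10 3-methoxy-2,5-bis(methoxymethoxy)-4-(3-methylbut-2-enyl)phenol
Conditions: Bu4NF (1.1 equiv), THF, 0 °C
Reagents that add atoms: none
Why: Fluoride cleavage of an aryl silyl ether, driven by the Si–F bond and the phenoxide leaving group; acetals and the olefin are inert to fluoride.

Step 7
Reactants: 10 3-methoxy-2,5-bis(methoxymethoxy)-4-(3-methylbut-2-enyl)phenol
Product: 12 2-hydroxy-4-methoxy-3,6-bis(methoxymethoxy)-5-(3-methylbut-2-enyl)benzaldehyde, via salicyl alcohol 11 (not isolated)
Conditions: MgCl2 (2.0 equiv), Et3N (4.0 equiv), (CH2O)n (6 equiv), THF, reflux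
Reagents that add atoms: paraformaldehyde (as formaldehyde), C=O
Why: Magnesium-mediated ortho-formylation (Casnati–Skattebøl type): the magnesium phenoxide delivers formaldehyde to the ortho carbon through a six-membered chelate, and an Oppenauer-type hydride transfer to a second formaldehyde oxidises salicyl alcohol 11 to the aldehyde. The only ring hydrogen left is ortho to the hydroxyl, and the basic medium spares the acetals and the olefin.

Step 8
Reactants: 13 1-bromo-2,4,5-trimethoxybenzene, 14 ethynyltrimethylsilane
Product: 15 trimethyl[(2,4,5-trimethoxyphenyl)ethynyl]silane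
Conditions: PdCl2(PhCN)2 (3 mol %), P(t-Bu)3 (6 mol %), CuI (2 mol %), i-Pr2NH, dioxane, rt to 40 °C
Reagents that add atoms: none
Why: Sonogashira coupling; the bulky electron-rich phosphine lets zerovalent palladium add to the electron-rich aryl bromide near room temperature, and the silyl group keeps the alkyne from coupling twice.

Step 9
Reactants: 12 2-hydroxy-4-methoxy-3,6-bis(methoxymethoxy)-5-(3-methylbut-2-enyl)benzaldehyde, 15 trimethyl[(2,4,5-trimethoxyphenyl)ethynyl]silane
Product: 16 7-methoxy-5,8-bis(methoxymethoxy)-6-(3-methylbut-2-enyl)-3-(2,4,5-trimethoxyphenyl)-2-(trimethylsilyl)chromen-4-one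
Conditions: [Cp*RhCl2]2 (2.5 mol %), Cu(OAc)2 (2.1 equiv), DMF, 100 °C, N2
Reagents that add atoms: none
Why: Proposed new method: after chloride–acetate exchange the phenoxide of 12 binds trivalent rhodium and acetate-assisted cleavage of the formyl C–H bond gives a five-membered acyl rhodacycle (Rh, O1, C8a, C4a, C4). Alkyne 15 then inserts into the Rh–acyl bond and forms C3–C4. Ring C closes by C–O reductive elimination from the resulting seven-membered oxarhodacycle (O1–C2, an oxidative [4+2] annulation), and Cu(OAc)2 returns monovalent rhodium to trivalent rhodium. The closest known reaction type is the rhodium-catalysed oxidative annulation of salicylaldehydes with diaryl, dialkyl and aryl–alkyl alkynes to 2,3-disubstituted chromones, in which an aryl group normally ends on C2; what is new is the use of an aryl(silyl)alkyne to reverse that sense. The selectivity needed is insertion with silicon on the rhodium-bound carbon: the α-silyl group stabilises the developing Rh–C bond, the electron-rich aryl group and the β-silicon both stabilise positive character at the carbon that receives the acyl group, and the bulky Me3Si group prefers the long Rh–C bond to the short new C–C bond, the same bias that places silicon next to the heteroatom in Larock heteroannulations. The direction of ring closure is fixed by the substrate, because of the two oxygens flanking the formyl group only the one on C8a is free. No stereocentre is formed. The trisubstituted prenyl olefin should not compete with the alkyne, the acetals tolerate the acetate-buffered medium, and any loss of the C2 silyl group after ring closure simply gives 17 ahead of step 10.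

Step 10
Reactants: 16 7-methoxy-5,8-bis(methoxymethoxy)-6-(3-methylbut-2-enyl)-3-(2,4,5-trimethoxyphenyl)-2-(trimethylsilyl)chromen-4-one
Product: 17 7-methoxy-5,8-bis(methoxymethoxy)-6-(3-methylbut-2-enyl)-3-(2,4,5-trimethoxyphenyl)chromen-4-one
Conditions: Bu4NF (1.2 equiv), AcOH (1.2 equiv), THF, 0 °C to rt
Reagents that add atoms: none
Why: Fluoride-induced protodesilylation of a C(sp2)–Si bond: C2 lies next to the ring oxygen and at the β-position of the enone, so the C2 carbanion, known from direct C2 metalation of chromones, is a good leaving group from pentacoordinate silicon. Acetic acid protonates it at once and keeps the medium from opening the pyranone.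

Step 11
Reactants: 17 7-methoxy-5,8-bis(methoxymethoxy)-6-(3-methylbut-2-enyl)-3-(2,4,5-trimethoxyphenyl)chromen-4-one
Product: 19 5,8-dihydroxy-7-methoxy-6-(3-methylbut-2-enyl)-3-(2,4,5-trimethoxyphenyl)chromen-4-one, via 8-O-MOM monoether 18 (not isolated)
Conditions: HCl (3 M aq.), MeOH (degassed), 40 °C, Ar
Reagents that add atoms: none
Why: Acid-catalysed acetal exchange with methanol, the usual last step for MOM-protected prenylated flavonoids; the ether peri to the carbonyl should go first (18). The freed C5 hydroxyl is held in a hydrogen bond to the C4 carbonyl, which tempers its addition to the prenyl olefin, and exclusion of air protects the hydroquinone.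

## Compound list

1 | 5-hydroxyvanillin (3,4-dihydroxy-5-methoxybenzaldehyde) | COc1cc(C=O)cc(O)c1O | starting material
2 | 3-hydroxy-5-methoxy-4-(methoxymethoxy)benzaldehyde | COCOc1c(O)cc(C=O)cc1OC | intermediate
3 | 3-methoxy-4-(methoxymethoxy)-5-[tri(propan-2-yl)silyloxy]benzaldehyde | COCOc1c(OC)cc(C=O)cc1O[Si](C(C)C)(C(C)C)C(C)C | intermediate
4 | [3-methoxy-4-(methoxymethoxy)-5-[tri(propan-2-yl)silyloxy]phenyl] formate (not isolated) | COCOc1c(OC)cc(OC=O)cc1O[Si](C(C)C)(C(C)C)C(C)C | intermediate
5 | 3-methoxy-4-(methoxymethoxy)-5-[tri(propan-2-yl)silyloxy]phenol | COCOc1c(OC)cc(O)cc1O[Si](C(C)C)(C(C)C)C(C)C | intermediate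
6 | [3-methoxy-2,5-bis(methoxymethoxy)phenoxy]tri(propan-2-yl)silane | COCOc1cc(OC)c(OCOC)c(O[Si](C(C)C)(C(C)C)C(C)C)c1 | intermediate
7 | prenyl bromide (1-bromo-3-methylbut-2-ene) | CC(C)=CCBr | starting material
8 | [2-methoxy-3,6-bis(methoxymethoxy)-4-[tri(propan-2-yl)silyloxy]phenyl]lithium (not isolated) | [Li]c1c(OC)c(OCOC)c(O[Si](C(C)C)(C(C)C)C(C)C)cc1OCOC | intermediate
9 | [3-methoxy-2,5-bis(methoxymethoxy)-4-(3-methylbut-2-enyl)phenoxy]tri(propan-2-yl)silane | CC(C)=CCc1c(OC)c(OCOC)c(O[Si](C(C)C)(C(C)C)C(C)C)cc1OCOC | intermediate
10 | 3-methoxy-2,5-bis(methoxymethoxy)-4-(3-methylbut-2-enyl)phenol | CC(C)=CCc1c(OC)c(OCOC)c(O)cc1OCOC | intermediate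
11 | 2-(hydroxymethyl)-5-methoxy-3,6-bis(methoxymethoxy)-4-(3-methylbut-2-enyl)phenol (not isolated) | CC(C)=CCc1c(OC)c(OCOC)c(O)c(CO)c1OCOC | intermediate
12 | 2-hydroxy-4-methoxy-3,6-bis(methoxymethoxy)-5-(3-methylbut-2-enyl)benzaldehyde | CC(C)=CCc1c(OC)c(OCOC)c(O)c(C=O)c1OCOC | intermediate
13 | 1-bromo-2,4,5-trimethoxybenzene | COc1cc(OC)c(Br)cc1OC | starting material
14 | ethynyltrimethylsilane | C#C[Si](C)(C)C | starting material
15 | trimethyl[(2,4,5-trimethoxyphenyl)ethynyl]silane | COc1cc(OC)c(C#C[Si](C)(C)C)cc1OC | intermediate
16 | 7-methoxy-5,8-bis(methoxymethoxy)-6-(3-methylbut-2-enyl)-3-(2,4,5-trimethoxyphenyl)-2-(trimethylsilyl)chromen-4-one | COCOc1c(CC=C(C)C)c(OC)c(OCOC)c2oc([Si](C)(C)C)c(-c3cc(OC)c(OC)cc3OC)c(=O)c12 | intermediate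
17 | 7-methoxy-5,8-bis(methoxymethoxy)-6-(3-methylbut-2-enyl)-3-(2,4,5-trimethoxyphenyl)chromen-4-one | COCOc1c(CC=C(C)C)c(OC)c(OCOC)c2occ(-c3cc(OC)c(OC)cc3OC)c(=O)c12 | intermediate
18 | 5-hydroxy-7-methoxy-8-(methoxymethoxy)-6-(3-methylbut-2-enyl)-3-(2,4,5-trimethoxyphenyl)chromen-4-one (not isolated) | COCOc1c(OC)c(CC=C(C)C)c(O)c2c(=O)c(-c3cc(OC)c(OC)cc3OC)coc12 | intermediate
19 | 5,8-dihydroxy-7-methoxy-6-(3-methylbut-2-enyl)-3-(2,4,5-trimethoxyphenyl)chromen-4-one | COc1cc(OC)c(-c2coc3c(O)c(OC)c(CC=C(C)C)c(O)c3c2=O)cc1OC | target

## Step count and least certain steps

Total: 11 steps. Longest linear sequence: 10 steps (steps 1 to 7 and 9 to 11, from 5-hydroxyvanillin); step 8 is the one-step alkyne branch.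

**Step 9 (key step, Proposed new method).**
- What may go wrong: insertion in the opposite orientation, which would place the aryl group on C2; copper-mediated desilylative homocoupling of the alkyne before it inserts; decarbonylation of the acyl rhodium species. Loss of the MOM ether ortho to the formyl group before ring closure would free a second hydroxyl and erase the control over the direction of closure.
- Why: the directing power of silicon has not been tested against the normal aryl preference in this reaction, and the medium is hot and oxidising.
- Fallback (known chemistry, from 12, rejoining at 17):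
  - Excess MeMgBr in THF would convert aldehyde 12 into racemic 1-[2-hydroxy-4-methoxy-3,6-bis(methoxymethoxy)-5-(3-methylbut-2-enyl)phenyl]ethanol F1.
  - MnO2 in CH2Cl2 would oxidise this benzylic alcohol to 1-[2-hydroxy-4-methoxy-3,6-bis(methoxymethoxy)-5-(3-methylbut-2-enyl)phenyl]ethanone F2.
  - Heating with N,N-dimethylformamide dimethyl acetal would give (E)-3-(dimethylamino)-1-[2-hydroxy-4-methoxy-3,6-bis(methoxymethoxy)-5-(3-methylbut-2-enyl)phenyl]prop-2-en-1-one F3.
  - I2 in CHCl3 at rt would cyclise the enaminone with loss of dimethylamine to 3-iodo-7-methoxy-5,8-bis(methoxymethoxy)-6-(3-methylbut-2-enyl)chromen-4-one F4.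
  - Suzuki–Miyaura coupling with commercial 2,4,5-trimethoxyphenylboronic acid (Pd(PPh3)4, Na2CO3, DME/H2O, 80 °C) would give 17.
  - This road fixes the aryl group on C3 by construction, at the cost of three extra steps and a brief exposure of the prenyl olefin to iodine.

**Step 10.**
- What may go wrong: fluoride or adventitious hydroxide adding at C2 and opening the pyranone, or sluggish C–Si cleavage under the buffered conditions.
- Why: C2 of a chromone is an electrophilic carbon.
- Fallback (from 16, rejoining at 19): treat 16 directly with HCl in methanol at 40 to 50 °C. The acetals should fall first to give 5,8-dihydroxy-7-methoxy-6-(3-methylbut-2-enyl)-3-(2,4,5-trimethoxyphenyl)-2-(trimethylsilyl)chromen-4-one F5. O-protonation of its carbonyl makes a 4-hydroxypyrylium ion, whose C2 silicon should be removed by methanol through the ylide, as 2-silylpyridinium ions are. This replaces nucleophilic attack on the heterocycle by electrophilic activation and shortens the route by one step, at the price of a longer acid exposure of the prenyl group.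

**Step 7.**
- What may go wrong: slow or incomplete C-formylation, magnesium-assisted loss of the neighbouring acetal, or condensation of salicyl alcohol 11 with a second phenol to a diarylmethane.
- Why: the reacting carbon is flanked on both sides and the ring is very electron-rich.
- Fallback (from 10, rejoining at 12): brominate the single free ring position with N-bromosuccinimide in CH2Cl2 at −78 °C to give 2-bromo-5-methoxy-3,6-bis(methoxymethoxy)-4-(3-methylbut-2-enyl)phenol F6. Then n-BuLi (2.2 equiv, THF, −78 °C) would effect deprotonation and bromine–lithium exchange, and DMF would give 12. The carbon nucleophile is thereby made irreversibly at the hindered site instead of relying on a reversible electrophilic attack.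

**Step 5.**
- What may go wrong: incomplete alkylation with proton return, bromine–lithium exchange with the allylic bromide followed by homocoupling, or attack at the tertiary allylic carbon to give the 1,1-dimethylallyl isomer.
- Why: allylic bromides offer an aryllithium several competing pathways.
- Fallback (from 6, through aryllithium 8, rejoining at 9): quench 8 with allyl bromide (CuBr·SMe2 catalysis), which has no regiochemical ambiguity, to give [3-methoxy-2,5-bis(methoxymethoxy)-4-(prop-2-enyl)phenoxy]tri(propan-2-yl)silane F7. Cross-metathesis with 2-methylbut-2-ene (second-generation Grubbs catalyst, CH2Cl2, 40 °C) would then convert the allyl group into the prenyl group of 9.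

**Step 1.**
- What may go wrong: alkylation of both catechol oxygens, or of O3 instead of O4.
- Why: the selectivity rests only on an acidity difference, and the O4 hydroxyl is the more hindered one.
- Fallback (from 1, rejoining at 3): silylate both phenols (TIPSOTf, 2,6-lutidine, CH2Cl2) to give 3-methoxy-4,5-bis[tri(propan-2-yl)silyloxy]benzaldehyde F8. One equivalent of Bu4NF at −78 °C should remove the silyl group para to the formyl group, whose phenoxide is the better leaving group, giving 4-hydroxy-3-methoxy-5-[tri(propan-2-yl)silyloxy]benzaldehyde F9. Any silyl migration between the neighbouring oxygens leads to the same, more stable phenoxide. MOMCl and i-Pr2NEt would then give 3, with the differentiation achieved by selective deprotection instead of selective alkylation.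

## Further compounds

F1 | step 9 | 1-[2-hydroxy-4-methoxy-3,6-bis(methoxymethoxy)-5-(3-methylbut-2-enyl)phenyl]ethanol (racemic) | CC(O)c1c(O)c(OCOC)c(OC)c(CC=C(C)C)c1OCOC
F2 | step 9 | 1-[2-hydroxy-4-methoxy-3,6-bis(methoxymethoxy)-5-(3-methylbut-2-enyl)phenyl]ethanone | CC(=O)c1c(O)c(OCOC)c(OC)c(CC=C(C)C)c1OCOC
F3 | step 9 | (E)-3-(dimethylamino)-1-[2-hydroxy-4-methoxy-3,6-bis(methoxymethoxy)-5-(3-methylbut-2-enyl)phenyl]prop-2-en-1-one | CN(C)/C=C/C(=O)c1c(O)c(OCOC)c(OC)c(CC=C(C)C)c1OCOC
F4 | step 9 | 3-iodo-7-methoxy-5,8-bis(methoxymethoxy)-6-(3-methylbut-2-enyl)chromen-4-one | COCOc1c(CC=C(C)C)c(OC)c(OCOC)c2occ(I)c(=O)c12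
F5 | step 10 | 5,8-dihydroxy-7-methoxy-6-(3-methylbut-2-enyl)-3-(2,4,5-trimethoxyphenyl)-2-(trimethylsilyl)chromen-4-one | COc1cc(OC)c(-c2c([Si](C)(C)C)oc3c(O)c(OC)c(CC=C(C)C)c(O)c3c2=O)cc1OC
F6 | step 7 | 2-bromo-5-methoxy-3,6-bis(methoxymethoxy)-4-(3-methylbut-2-enyl)phenol | CC(C)=CCc1c(OC)c(OCOC)c(O)c(Br)c1OCOC
F7 | step 5 | [3-methoxy-2,5-bis(methoxymethoxy)-4-(prop-2-enyl)phenoxy]tri(propan-2-yl)silane | C=CCc1c(OC)c(OCOC)c(O[Si](C(C)C)(C(C)C)C(C)C)cc1OCOC
F8 | step 1 | 3-methoxy-4,5-bis[tri(propan-2-yl)silyloxy]benzaldehyde | COc1cc(C=O)cc(O[Si](C(C)C)(C(C)C)C(C)C)c1O[Si](C(C)C)(C(C)C)C(C)C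
F9 | step 1 | 4-hydroxy-3-methoxy-5-[tri(propan-2-yl)silyloxy]benzaldehyde | COc1cc(C=O)cc(O[Si](C(C)C)(C(C)C)C(C)C)c1O
A1 | alternative 1 | 5-hydroxy-7-methoxy-6-(3-methylbut-2-enyl)-3-(2,4,5-trimethoxyphenyl)chromen-4-one | COc1cc(OC)c(-c2coc3cc(OC)c(CC=C(C)C)c(O)c3c2=O)cc1OC
A2 | alternative 1 | 2-(2-diazoacetyl)-5-(2,4,5-trimethoxyphenyl)pyran-4-one | [N-]=[N+]=CC(=O)c1cc(=O)c(-c2cc(OC)c(OC)cc2OC)co1
A3 | alternative 1 | 1-methoxy-5-methylhex-4-en-1-yne | COC#CCC=C(C)C
A4 | alternative 2 | 5,8-bis(benzyloxy)-7-methoxy-6-(3-methylbut-2-enyl)-3-(2,4,5-trimethoxyphenyl)chromen-4-one | COc1cc(OC)c(-c2coc3c(OCc4ccccc4)c(OC)c(CC=C(C)C)c(OCc4ccccc4)c3c2=O)cc1OC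
A5 | alternative 2 | (Z)-3-[2,5-bis(benzyloxy)-3-methoxy-4-(3-methylbut-2-enyl)phenoxy]-2-(2,4,5-trimethoxyphenyl)prop-2-enoic acid | OC(=O)/C(=C\Oc1cc(OCc2ccccc2)c(CC=C(C)C)c(OC)c1OCc1ccccc1)c1cc(OC)c(OC)cc1OC
A6 | alternative 3 | 7-methoxy-5-(methoxymethoxy)-6-(3-methylbut-2-enyl)-3-(2,4,5-trimethoxyphenyl)chromen-4-one | COCOc1c(CC=C(C)C)c(OC)cc2occ(-c3cc(OC)c(OC)cc3OC)c(=O)c12
A7 | alternative 3 | [5-methoxy-3-(methoxymethoxy)-4-(3-methylbut-2-enyl)-2-(trimethylsilyl)phenyl] trifluoromethanesulfonate | COCOc1c(CC=C(C)C)c(OC)cc(OS(=O)(=O)C(F)(F)F)c1[Si](C)(C)C
A8 | alternative 3 | methyl 3-hydroxy-2-(2,4,5-trimethoxyphenyl)prop-2-enoate | COC(=O)C(=CO)c1cc(OC)c(OC)cc1OC
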